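## Analysis of the target

Compound 18 is a 7-hydroxyisoflavone: a 4H-chromen-4-one (benzo ring A fused to pyranone ring C) whose C3 carries ring B. Ring B is the benzene ring of a 2,2-dimethyl-2H-chromene. It is bonded to C3 through chromene C5, carries OMe at chromene C7 and a free OH at chromene C8, and the pyran oxygen sits on C8a, so three oxygens are contiguous. There is no stereocentre; every problem is one of regiochemistry and chemoselectivity. The sensitive groups are the electron-rich chromene double bond (easily protonated, prone to cationic dimerisation and to oxidation), the pyranone (open to conjugate addition at C2 and ring opening) and two phenols of different acidity. The synthesis is hard because the C3–aryl junction lies next to the vinyl-bearing C4a of a ring whose three oxygens must be told apart, and because ring C has to be formed without harming the chromene. The strategy rests on ring C itself: C2 bears only hydrogen and is bound to O1, and C4 is a ketone between C4a of ring A and the aryl-bearing C3. Read backwards, O1–C2(H) is an aryl formate on ring A and C3/C4 are the two carbons of a diaryl alkyne, so ring C is the formal metathesis product of a formate C=O with that alkyne.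

## Retrosynthetic reasoning

**18 from 17.** The two phenols are released last. Ring B carries an acetate, because an ester oxygen para to the alkyne carbon makes ring B a poor cation-stabilising ring in the key step. Ring A carries a tert-butyldimethylsilyl ether, which keeps the C7 oxygen a donor and survives acid. Both fall together under mild basic alcoholysis.

**17 from 14 (key disconnection).** Ring C is opened at C2–C3 and the C4 oxygen is returned to C2, which gives aryl formate 14, an isomer of 17 that holds exactly the atoms of ring C. A concerted [2+2]/oxete path is open only in the five-membered sense and would give a 3-aroylbenzofuran. In the six-membered sense the oxete would have to bridge C2 and C4 of ring C with a bridgehead double bond, and a vinyl cation held inside ring C could not overlap with ring A. The forward reaction is therefore designed as a proton-started, oxygen-first relay: the formyl oxygen is delivered to C4 through an open vinyl cation that ring A does stabilise, keto formate 15 results, and its enol closes C2–C3 to 16, which dehydrates. The bonds formed and the ring closed are those of a formate–alkyne metathesis.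

**14 from 13 from 12.** The formate is too labile to amines, transition-metal catalysts and chromatography to be carried, so it is put on phenol 13 directly before the key step. Phenol 13 cannot be free during the alkyne-forming coupling, because a hydroxyl ortho to the alkyne adds to it under those conditions and gives a 2-arylbenzofuran. It is carried as tetrahydropyranyl ether 12, which is cleaved at an acidity too low to touch the acetate, the silyl ether or the chromene.

**12 from 8 and 11.** The bond between the alkyne and ring A is cut (Sonogashira coupling). Ring B offers a carbon substituent at chromene C5 from the start, and ring A is available as an iodide, so the route becomes convergent and the position of the future C3–aryl bond is never in question.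

**11 from 10 from 9.** The two hydroxyls of 9 are told apart by hindrance. The one next to iodine is shielded, so the silyl group goes to the other, which is the oxygen that must be the donor at C7. The remaining hydroxyl is then masked as the acetal.

**8 from 6 via 7, and 6 from 5.** The terminal alkyne comes from aldehyde 5 by one-carbon homologation. An aryl acetate would not survive that basic step or the earlier ones, so a methoxymethyl ether is carried from the beginning and exchanged for the acetate once the alkyne is in place, without isolating phenol 7.

**5 from 4, 4 from 2 and 3, 2 from 1.** The pyran ring of ring B is cut back to aryl propargyl ether 4 (Claisen rearrangement and electrocyclisation). Only one ortho position is free, so the annulation can only occur between the ether oxygen and the formyl group. Ether 4 comes from phenol 2 and chloride 3, and 2 from 1 by etherification of the more acidic hydroxyl para to the formyl group. With 1 as starting material the formyl carbon that becomes C3 of ring C is in place from the first step.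

## Alternatives that were turned down

**Alternative 1:** Ring C is cut at O1–C8a and C4–C4a, so ring A is delivered as an aryne, and O1, C2, C3 and C4 come from an α-formyl arylacetate of ring B.
- Forward key step: CsF would unmask a 3-triflyloxy aryne from silyl bis-triflate A1. The enol oxygen of formyl ester A2 would add to the aryne carbon far from the remaining triflate, and the aryl anion next to that triflate would attack the ester and close ring C to chromone triflate A3.
- For: two bonds and ring C form in one operation. The conditions never expose the chromene double bond to acid, so on this point it is safer than the chosen route. The triflate fixes the orientation of the addition.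
- Against: 18 has hydrogen at C5, so the triflate of A3 must be reduced off before two MOM ethers are removed. Enolates of 1,3-dicarbonyl compounds normally attack arynes through carbon and end in insertion into the C–C bond, so the required O-arylation runs against the innate preference. An aryl anion ortho to a triflate can also expel it instead of acylating. A1 and A2 each need several steps; A2 lies at least three steps beyond an aldehyde of the type of 5.
- Comparison: it is longer after the key step and rests on an O-versus-C selectivity for which the substrate offers no handle. Precursor 14 contains exactly the atoms of ring C and its selectivity is set by two protecting groups.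

**Alternative 2:** The bond from chromone C3 to chromene C5 and the O1–C2 bond are cut. Ring B is used as the unactivated chromenol A4 and rings A/C as enaminone A5.
- Forward key step: PhI(OAc)2 in a fluorinated alcohol would oxidise A4 to an electrophilic phenoxonium-type species. The α-carbon of A5 would bond para to the phenol oxygen (chromene C5), and the ring A hydroxyl would add to the iminium carbon and expel the amine, giving isoflavone A6.
- For: it is by far the shortest plan. It needs no halide, aldehyde or alkyne, no protecting group on ring B and only one MOM ether to remove. On step economy it is clearly stronger than the chosen route.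
- Against: the oxidant does not distinguish well between the phenol of A4, the chromene double bond, the enaminone and the free phenol of A5. An oxidised guaiacol-type phenol is attacked as readily at the methoxy-bearing ortho carbon as at the para carbon, which is also flanked by the vinyl-bearing C4a. A6 is a more electron-rich phenol than A4 with its para position substituted, so over-oxidation of the product is built in.
- Comparison: the chosen route needs about twice as many steps, but it derives the C3–aryl bond from the formyl carbon already present in 1 and keeps oxidants away from the chromene and the phenols. Alternative 2 has no element that fixes the site of C–C bond formation.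

**Alternative 3:** Ring C is cut at C4–C4a and C3–C4, and C4 is supplied by carbon monoxide A8. The precursor is o-iodoaryl styryl ether A7, in which O1–C2 and C2=C3 are already in place.
- Forward key step: zerovalent palladium, formed from Pd(OAc)2 and 1,3-bis(diphenylphosphino)propane, would insert into the C–I bond and A8 into the aryl–palladium bond. The acyl–palladium bond would add across the enol ether in the 6-endo sense (acyl to the aryl-bearing carbon), and elimination would give pyranone A9.
- For: the conditions are basic and do not endanger the chromene, and the MOM ethers are robust. Carbonylative palladium annulations of o-iodophenol derivatives are established reaction types, so this key step stands closer to precedent than that of the chosen route.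
- Against: acyl–palladium addition to an enol ether prefers to place the acyl group on the oxygen-bearing carbon, and that 5-exo mode leads to the aurone skeleton. After a syn addition in the endo sense the hydrogen on C3 is anti to palladium, so elimination needs a prior epimerisation. Cyclisation before A8 is taken up competes. A7 needs a stereodefined O-vinylation with a β-halostyrene of ring B, which brings the step count to about that of the chosen route.
- Comparison: both plans have an endo-versus-exo question. Here the innate electronic and ring-size preferences both point the wrong way, while in the chosen route the protecting groups on rings A and B steer the oxygen to C4.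

Key step: step 11

Remark: the tetrahydropyranyl ethers 11 and 12 have a stereocentre at the acetal carbon; they are made and used as racemates and this centre is removed in step 9.

## Route

**Step 1**
Reactants: 1 3,4-dihydroxy-5-methoxybenzaldehyde
Product: 2 3-hydroxy-5-methoxy-4-(methoxymethoxy)benzaldehyde
Conditions: MOMCl (1.05 equiv), K2CO3 (1.1 equiv), acetone, 0 °C to rt
Reagents that add atoms: chloromethyl methyl ether, COCCl
Why: Williamson-type O-alkylation; the 4-hydroxyl is para to the formyl group and clearly the more acidic phenol, so one equivalent of a weak base forms and alkylates only its phenoxide, and the neighbouring 3-OH stays free for step 2.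

**Step 2**
Reactants: 2 3-hydroxy-5-methoxy-4-(methoxymethoxy)benzaldehyde; 3 3-chloro-3-methylbut-1-yne
Product: 4 3-methoxy-4-(methoxymethoxy)-5-[(2-methylbut-3-yn-2-yl)oxy]benzaldehyde
Conditions: DBU, CuCl2 (1 mol %), MeCN, 0 °C
Reagents that add atoms: none
Why: CuCl2-catalysed propargylic substitution of the tertiary chloride by the phenoxide, the usual entry to aryl 1,1-dimethylpropargyl ethers; base and temperature are mild enough for the aldehyde and the MOM acetal.

**Step 3**
Reactants: 4 3-methoxy-4-(methoxymethoxy)-5-[(2-methylbut-3-yn-2-yl)oxy]benzaldehyde
Product: 5 7-methoxy-8-(methoxymethoxy)-2,2-dimethyl-2H-chromene-5-carbaldehyde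
Conditions: N,N-diethylaniline, 180 °C
Reagents that add atoms: none
Why: Aromatic propargyl Claisen rearrangement followed by enolisation, 1,5-hydrogen shift and oxa-6π electrocyclisation (thermal chromene annulation). The other ortho position carries the MOM ether, so the new C–C bond can only form at the carbon between the ether oxygen and the formyl group, which is the substitution pattern of ring B.

**Step 4**
Reactants: 5 7-methoxy-8-(methoxymethoxy)-2,2-dimethyl-2H-chromene-5-carbaldehyde
Product: 6 5-ethynyl-7-methoxy-8-(methoxymethoxy)-2,2-dimethyl-2H-chromene
Conditions: dimethyl (1-diazo-2-oxopropyl)phosphonate, K2CO3, MeOH, 0 °C to rt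
Reagents that add atoms: dimethyl (1-diazo-2-oxopropyl)phosphonate, COP(=O)(OC)C(=[N+]=[N-])C(C)=O
Why: Ohira–Bestmann variant of the Seyferth–Gilbert homologation: deacylation of the reagent in the flask, Horner–Wadsworth–Emmons-type addition to the aldehyde, loss of N2 and a 1,2-shift give the terminal alkyne. The MOM ether and the chromene are inert to K2CO3 in MeOH, which an aryl acetate would not be.

**Step 5**
Reactants: 6 5-ethynyl-7-methoxy-8-(methoxymethoxy)-2,2-dimethyl-2H-chromene
Product: 8 5-ethynyl-7-methoxy-2,2-dimethyl-2H-chromen-8-yl acetate, via chromenol 7 (not isolated)
Conditions: HCl (1 M in MeOH), 40 °C; evaporation; then Ac2O, pyridine, DMAP (cat.), CH2Cl2, 0 °C to rt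
Reagents that add atoms: acetic anhydride, CC(=O)OC(C)=O
Why: Acid-catalysed acetal exchange removes the MOM group, and the air-sensitive electron-rich phenol 7 is acetylated directly (DMAP-catalysed O-acylation). The acetate is placed only now because the basic steps before it would cleave or shift it; dilute HCl in MeOH is a standard way to remove phenolic MOM groups beside 2,2-dimethylchromenes.

**Step 6**
Reactants: 9 4-iodobenzene-1,3-diol
Product: 10 5-[(tert-butyldimethylsilyl)oxy]-2-iodophenol
Conditions: TBSCl (1.0 equiv), imidazole, DMF, −20 to 0 °C
Reagents that add atoms: tert-butyldimethylsilyl chloride, CC(C)(C)[Si](C)(C)Cl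
Why: Silylation of the less hindered phenol; the hydroxyl next to the large iodine is shielded and its oxygen is the poorer nucleophile, so one equivalent of TBSCl at low temperature should go to the hydroxyl para to iodine, as mono-O-alkylations of 4-halo-resorcinols do.

**Step 7**
Reactants: 10 5-[(tert-butyldimethylsilyl)oxy]-2-iodophenol
Product: 11 rac-tert-butyl{4-iodo-3-[(tetrahydro-2H-pyran-2-yl)oxy]phenoxy}dimethylsilane
Conditions: 3,4-dihydro-2H-pyran, PPTS (10 mol %), CH2Cl2, rt
Reagents that add atoms: 3,4-dihydro-2H-pyran, C1=COCCC1
Why: Acid-catalysed addition of the phenol to the enol ether (tetrahydropyranylation). The acetal masks the ortho hydroxyl, which would otherwise add to the new alkyne under the coupling conditions and give a benzofuran.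

**Step 8**
Reactants: 8 5-ethynyl-7-methoxy-2,2-dimethyl-2H-chromen-8-yl acetate; 11 rac-tert-butyl{4-iodo-3-[(tetrahydro-2H-pyran-2-yl)oxy]phenoxy}dimethylsilane
Product: 12 rac-5-({4-[(tert-butyldimethylsilyl)oxy]-2-[(tetrahydro-2H-pyran-2-yl)oxy]phenyl}ethynyl)-7-methoxy-2,2-dimethyl-2H-chromen-8-yl acetate
Conditions: PdCl2(PPh3)2 (3 mol %), CuI (5 mol %), Et3N, THF, degassed, 40 °C
Reagents that add atoms: none
Why: Sonogashira coupling: oxidative addition of the aryl iodide to zerovalent palladium, alkynyl transfer mediated by CuI and Et3N, reductive elimination. A tertiary amine at 40 °C leaves the aryl acetate, the silyl ether and the acetal untouched.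

**Step 9**
Reactants: 12 rac-5-({4-[(tert-butyldimethylsilyl)oxy]-2-[(tetrahydro-2H-pyran-2-yl)oxy]phenyl}ethynyl)-7-methoxy-2,2-dimethyl-2H-chromen-8-yl acetate
Product: 13 5-({4-[(tert-butyldimethylsilyl)oxy]-2-hydroxyphenyl}ethynyl)-7-methoxy-2,2-dimethyl-2H-chromen-8-yl acetate
Conditions: PPTS (20 mol %), MeOH/THF, 40 °C
Reagents that add atoms: none
Why: Mild acid-catalysed acetal exchange with MeOH; an aryl tetrahydropyranyl ether is cleaved at an acidity that does not touch the aryl acetate, the aryl silyl ether or the chromene. With no metal present the o-alkynylphenol should not cyclise.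

**Step 10**
Reactants: 13 5-({4-[(tert-butyldimethylsilyl)oxy]-2-hydroxyphenyl}ethynyl)-7-methoxy-2,2-dimethyl-2H-chromen-8-yl acetate
Product: 14 2-[(8-acetoxy-7-methoxy-2,2-dimethyl-2H-chromen-5-yl)ethynyl]-5-[(tert-butyldimethylsilyl)oxy]phenyl formate
Conditions: acetic formic anhydride (2 equiv), pyridine (1.1 equiv), CH2Cl2, −20 to 0 °C; non-aqueous work-up
Reagents that add atoms: acetic formic anhydride, CC(=O)OC=O
Why: O-Formylation of the phenol by the mixed anhydride, which transfers its formyl group because that carbonyl is the less hindered and more electrophilic one. The aryl formate is sensitive to water, amines and silica, hence the low temperature, the weak base and the non-aqueous isolation; it is used at once.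

**Step 11**
Reactants: 14 2-[(8-acetoxy-7-methoxy-2,2-dimethyl-2H-chromen-5-yl)ethynyl]-5-[(tert-butyldimethylsilyl)oxy]phenyl formate
Product: 17 5-{7-[(tert-butyldimethylsilyl)oxy]-4-oxo-4H-chromen-3-yl}-7-methoxy-2,2-dimethyl-2H-chromen-8-yl acetate, via keto formate 15 (not isolated), via hydroxychromanone 16 (not isolated)
Conditions: TfOH (10 mol %), H2O (30 mol %), HFIP (0.02 M), 0 °C to rt
Reagents that add atoms: none
Why: Proposed new method: the closest known reaction type is the acid-catalysed ring-closing alkyne–carbonyl metathesis of aldehydes and ketones, extended here to a formate ester, with ester-assisted alkyne hydration and the formate-based ring closure of 2-hydroxydeoxybenzoins as precedents for the single events. An oxete spanning C2 and C4 of a six-membered ring would be a bridged bridgehead alkene, so the oxygen is moved stepwise: TfOH protonates the alkyne at the carbon bearing ring B, which leaves an open vinyl cation at C4 conjugated with ring A, and the formyl oxygen closes onto it (6-exo-dig) to a 1,3-benzodioxinium ion. Water adds at the former formyl carbon and the ion collapses to keto formate 15, in which the original formyl oxygen is the C4 ketone and the one-carbon unit is still an ester of the ring A oxygen. The enol of 15 attacks the protonated formate carbon through C3, which forms C2–C3 and closes ring C in a 6-(enolendo)-exo-trig aldol-type closure to hemiacetal 16, and loss of water across C2–C3 gives pyranone 17 and returns the water, so the net change is an isomerisation driven by the aromatic-like chromone. The two transient stereocentres of 16 (C2 and C3) are lost in the dehydration and no stereocentre remains. The step needs protonation at the ring B carbon and not at the ring A carbon, and no direct 5-exo attack of the ring A alkyne carbon on the activated formate (which would give a 3-aroylbenzofuran): the para silyloxy group makes ring A the better cation-stabilising ring, the para acetate and the two meta ether oxygens keep ring B from competing, and a formate is too weak an electrophile for the direct path. High dilution and a catalytic amount of acid are meant to keep the electron-rich chromene double bond of ring B from cationic dimerisation.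

**Step 12**
Reactants: 17 5-{7-[(tert-butyldimethylsilyl)oxy]-4-oxo-4H-chromen-3-yl}-7-methoxy-2,2-dimethyl-2H-chromen-8-yl acetate
Product: 18 7-hydroxy-3-(8-hydroxy-7-methoxy-2,2-dimethyl-2H-chromen-5-yl)-4H-chromen-4-one
Conditions: K2CO3 (2 equiv), MeOH, 0 °C to rt; then aq. NH4Cl
Reagents that add atoms: none
Why: Base-catalysed methanolysis of the aryl acetate and cleavage of the aryl silyl ether, which is activated as the silyl ether of a vinylogous acid (7-hydroxychromone). Once the C7 phenoxide has formed it donates into the pyranone and shields C2 against conjugate addition of methoxide, so ring C should survive.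

## Compound list

1 | 3,4-dihydroxy-5-methoxybenzaldehyde (5-hydroxyvanillin) | COc1cc(C=O)cc(O)c1O | starting material
2 | 3-hydroxy-5-methoxy-4-(methoxymethoxy)benzaldehyde | COCOc1c(O)cc(C=O)cc1OC | intermediate
3 | 3-chloro-3-methylbut-1-yne | C#CC(C)(C)Cl | starting material
4 | 3-methoxy-4-(methoxymethoxy)-5-[(2-methylbut-3-yn-2-yl)oxy]benzaldehyde | COCOc1c(OC)cc(C=O)cc1OC(C)(C)C#C | intermediate
5 | 7-methoxy-8-(methoxymethoxy)-2,2-dimethyl-2H-chromene-5-carbaldehyde | COCOc1c(OC)cc(C=O)c2c1OC(C)(C)C=C2 | intermediate
6 | 5-ethynyl-7-methoxy-8-(methoxymethoxy)-2,2-dimethyl-2H-chromene | COCOc1c(OC)cc(C#C)c2c1OC(C)(C)C=C2 | intermediate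
7 | 5-ethynyl-7-methoxy-2,2-dimethyl-2H-chromen-8-ol | COc1cc(C#C)c2c(c1O)OC(C)(C)C=C2 | intermediate
8 | 5-ethynyl-7-methoxy-2,2-dimethyl-2H-chromen-8-yl acetate | CC(=O)Oc1c(OC)cc(C#C)c2c1OC(C)(C)C=C2 | intermediate
9 | 4-iodobenzene-1,3-diol (4-iodoresorcinol) | Oc1ccc(I)c(O)c1 | starting material
10 | 5-[(tert-butyldimethylsilyl)oxy]-2-iodophenol | CC(C)(C)[Si](C)(C)Oc1ccc(I)c(O)c1 | intermediate
11 | rac-tert-butyl{4-iodo-3-[(tetrahydro-2H-pyran-2-yl)oxy]phenoxy}dimethylsilane (racemic at the acetal carbon) | CC(C)(C)[Si](C)(C)Oc1ccc(I)c(OC2CCCCO2)c1 | intermediate
12 | rac-5-({4-[(tert-butyldimethylsilyl)oxy]-2-[(tetrahydro-2H-pyran-2-yl)oxy]phenyl}ethynyl)-7-methoxy-2,2-dimethyl-2H-chromen-8-yl acetate (racemic at the acetal carbon) | CC(=O)Oc1c(OC)cc(C#Cc3ccc(O[Si](C)(C)C(C)(C)C)cc3OC4CCCCO4)c2c1OC(C)(C)C=C2 | intermediate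
13 | 5-({4-[(tert-butyldimethylsilyl)oxy]-2-hydroxyphenyl}ethynyl)-7-methoxy-2,2-dimethyl-2H-chromen-8-yl acetate | CC(=O)Oc1c(OC)cc(C#Cc3ccc(O[Si](C)(C)C(C)(C)C)cc3O)c2c1OC(C)(C)C=C2 | intermediate
14 | 2-[(8-acetoxy-7-methoxy-2,2-dimethyl-2H-chromen-5-yl)ethynyl]-5-[(tert-butyldimethylsilyl)oxy]phenyl formate | O=COc1cc(O[Si](C)(C)C(C)(C)C)ccc1C#Cc1cc(OC)c(OC(C)=O)c2c1C=CC(C)(C)O2 | intermediate
15 | 2-[(8-acetoxy-7-methoxy-2,2-dimethyl-2H-chromen-5-yl)acetyl]-5-[(tert-butyldimethylsilyl)oxy]phenyl formate | O=COc1cc(O[Si](C)(C)C(C)(C)C)ccc1C(=O)Cc1cc(OC)c(OC(C)=O)c2c1C=CC(C)(C)O2 | intermediate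
16 | 5-{7-[(tert-butyldimethylsilyl)oxy]-2-hydroxy-4-oxo-3,4-dihydro-2H-chromen-3-yl}-7-methoxy-2,2-dimethyl-2H-chromen-8-yl acetate (mixture of stereoisomers at C2 and C3 of the chromanone, both lost on dehydration) | CC(=O)Oc1c(OC)cc(C2C(O)Oc3cc(O[Si](C)(C)C(C)(C)C)ccc3C2=O)c2c1OC(C)(C)C=C2 | intermediate
17 | 5-{7-[(tert-butyldimethylsilyl)oxy]-4-oxo-4H-chromen-3-yl}-7-methoxy-2,2-dimethyl-2H-chromen-8-yl acetate | CC(=O)Oc1c(OC)cc(-c2coc3cc(O[Si](C)(C)C(C)(C)C)ccc3c2=O)c2c1OC(C)(C)C=C2 | intermediate
18 | 7-hydroxy-3-(8-hydroxy-7-methoxy-2,2-dimethyl-2H-chromen-5-yl)-4H-chromen-4-one | COc1cc(-c2coc3cc(O)ccc3c2=O)c2c(c1O)OC(C)(C)C=C2 | target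

## Step count and least certain steps

Total: 12 steps (the deprotection and acetylation of step 5 are run without isolating 7). Longest linear sequence: 10 steps, from 1 through steps 1–5 and 8–12.

**Step 11 (key step, new method).**
- What may go wrong: acid-induced cationic dimerisation of the ring B chromene double bond; hydrolytic loss of the formyl group before the C2–C3 bond forms, which stalls the sequence at the ketone stage; or closure in the five-membered sense through attack of the ring A alkyne carbon on the formate. A π-acidic Lewis acid such as In(OTf)3 was not chosen, because it would also invite attack of the ring A ester oxygen on the alkyne.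
- Fallback (known chemistry), from 13 to 18: 13 is acetylated (Ac2O, pyridine) to diaryl alkyne diacetate F1. F1 is hydrated with Ph3PAuNTf2 in wet 1,4-dioxane; the ring A acetate carbonyl and the donor ring A both direct the oxygen to the carbon next to ring A, and with no free hydroxyl a benzofuran cannot form, so keto diacetate F2 should result. K2CO3 in MeOH removes both acetates and the silyl ether to give trihydroxy deoxybenzoin F3. The classical one-carbon ring closure of a 2-hydroxydeoxybenzoin with DMF, BF3·OEt2 and MsCl, which tolerates free phenols, then gives 18.

**Step 10.**
- What may go wrong: loss of the formyl group by base-induced decarbonylation or by hydrolysis during isolation, and competing transfer of the acetyl group of the mixed anhydride.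
- Fallback, from 13 to 17: the formate is not isolated. 13 is treated with acetic formic anhydride without base, the volatiles are removed under vacuum, and the residue is dissolved in HFIP and submitted directly to the conditions of step 11. No new compound arises (F0).

**Step 6.**
- What may go wrong: poor site selectivity between the two hydroxyls, and double silylation.
- Fallback, from 9 to 10: both hydroxyls are silylated (TBSCl, 2.2 equiv, imidazole) to bis-silyl ether F4. One silyl group is then removed with a substoichiometric amount of K2CO3 in MeOH at low temperature. The silyl ether of the more acidic, iodine-flanked phenol is the better leaving group, so the selection rests on acidity instead of hindrance.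

**Step 2.**
- What may go wrong: elimination of the tertiary propargylic chloride and slow etherification of the flanked phenol.
- Fallback, from 2 to 5: the propargyl ether is bypassed. Phenol 2 is condensed with 3-methylbut-2-enal in the presence of PhB(OH)2 and AcOH in toluene at reflux with removal of water (ortho-quinone methide formation and oxa-6π electrocyclisation). Ring closure is again possible only at the carbon next to the formyl group. No new compound arises (F0).

**Step 12.**
- What may go wrong: conjugate addition of methoxide at C2 and opening of ring C before the C7 phenoxide has formed.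
- Fallback, from 17 to 18, without base: the silyl ether is removed first with Et3N·3HF in THF to give 7-hydroxy isoflavone acetate F5, and the acetate is then removed by acid-catalysed methanolysis (HCl in MeOH, rt).

## Further compounds

F1 | step 11 | 2-[(8-acetoxy-7-methoxy-2,2-dimethyl-2H-chromen-5-yl)ethynyl]-5-[(tert-butyldimethylsilyl)oxy]phenyl acetate | CC(=O)Oc1cc(O[Si](C)(C)C(C)(C)C)ccc1C#Cc1cc(OC)c(OC(C)=O)c2c1C=CC(C)(C)O2
F2 | step 11 | 2-[(8-acetoxy-7-methoxy-2,2-dimethyl-2H-chromen-5-yl)acetyl]-5-[(tert-butyldimethylsilyl)oxy]phenyl acetate | CC(=O)Oc1cc(O[Si](C)(C)C(C)(C)C)ccc1C(=O)Cc1cc(OC)c(OC(C)=O)c2c1C=CC(C)(C)O2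
F3 | step 11 | 1-(2,4-dihydroxyphenyl)-2-(8-hydroxy-7-methoxy-2,2-dimethyl-2H-chromen-5-yl)ethan-1-one | COc1cc(CC(=O)c2ccc(O)cc2O)c2c(c1O)OC(C)(C)C=C2
F0 | step 10 | none | none
F4 | step 6 | [(4-iodo-1,3-phenylene)bis(oxy)]bis[tert-butyl(dimethyl)silane] | CC(C)(C)[Si](C)(C)Oc1ccc(I)c(O[Si](C)(C)C(C)(C)C)c1
F0 | step 2 | none | none
F5 | step 12 | 5-(7-hydroxy-4-oxo-4H-chromen-3-yl)-7-methoxy-2,2-dimethyl-2H-chromen-8-yl acetate | CC(=O)Oc1c(OC)cc(-c2coc3cc(O)ccc3c2=O)c2c1OC(C)(C)C=C2
A1 | alternative 1 | 5-(methoxymethoxy)-2-(trimethylsilyl)-1,3-phenylene bis(trifluoromethanesulfonate) | COCOc1cc(OS(=O)(=O)C(F)(F)F)c([Si](C)(C)C)c(OS(=O)(=O)C(F)(F)F)c1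
A2 | alternative 1 | methyl 2-[7-methoxy-8-(methoxymethoxy)-2,2-dimethyl-2H-chromen-5-yl]-3-oxopropanoate | COC(=O)C(C=O)c1cc(OC)c(OCOC)c2c1C=CC(C)(C)O2
A3 | alternative 1 | 3-[7-methoxy-8-(methoxymethoxy)-2,2-dimethyl-2H-chromen-5-yl]-7-(methoxymethoxy)-4-oxo-4H-chromen-5-yl trifluoromethanesulfonate | COCOc1cc(OS(=O)(=O)C(F)(F)F)c2c(c1)occ(-c1cc(OC)c(OCOC)c3c1C=CC(C)(C)O3)c2=O
A4 | alternative 2 | 7-methoxy-2,2-dimethyl-2H-chromen-8-ol | COc1ccc2c(c1O)OC(C)(C)C=C2
A5 | alternative 2 | (E)-3-(dimethylamino)-1-[2-hydroxy-4-(methoxymethoxy)phenyl]prop-2-en-1-one | COCOc1ccc(C(=O)/C=C/N(C)C)c(O)c1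
A6 | alternative 2 | 3-(8-hydroxy-7-methoxy-2,2-dimethyl-2H-chromen-5-yl)-7-(methoxymethoxy)-4H-chromen-4-one | COCOc1ccc2c(c1)occ(-c1cc(OC)c(O)c3c1C=CC(C)(C)O3)c2=O
A7 | alternative 3 | 5-{(E)-2-[2-iodo-5-(methoxymethoxy)phenoxy]ethenyl}-7-methoxy-8-(methoxymethoxy)-2,2-dimethyl-2H-chromene | COCOc1ccc(I)c(O/C=C/c2cc(OC)c(OCOC)c3c2C=CC(C)(C)O3)c1
A8 | alternative 3 | carbon monoxide | [C-]#[O+]
A9 | alternative 3 | 3-[7-methoxy-8-(methoxymethoxy)-2,2-dimethyl-2H-chromen-5-yl]-7-(methoxymethoxy)-4H-chromen-4-one | COCOc1ccc2c(c1)occ(-c1cc(OC)c(OCOC)c3c1C=CC(C)(C)O3)c2=O
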